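Cooling from 25 °C to 10 °C raises the early ratio of E to G, the selectivity factor S. The first readings of violet and blue give 1.10, and the early readings of grey and red give 3.33, both with the scatter of readings. The earlier runs held Q at 0.075 M, so any dependence on [Q] is a supposition here. If E takes up Q and G does not, S is proportional to [Q], and the quantity to carry is the selectivity per unit of [Q] at 25 °C, 14.7 M⁻¹.

| flask | Z | Q | D | temperature | remark | time |
|---|---|---|---|---|---|---|
| grey | 0.050 M | 0.075 M | 1 mM | 10 °C | run made earlier |  |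
| violet | 0.070 M | 0.075 M | 1 mM | 25 °C | run made earlier |  |
| red | 0.11 M | 0.075 M | 1 mM | 10 °C | run made earlier |  |
| blue | 0.050 M | 0.075 M | 0.50 mM | 25 °C | run made earlier |  |
| elm | 0.050 M (fed, over 5.0 h) | 0.0750 M | 1.00 mM | 25 °C | all else is in the flask from the start; the feed brings no volume worth counting | 5.0 d |
| larch | 0.050 M | 0.0750 M | 1.00 mM | 25 °C | everything together at the start | 5.0 d |
| birch | 0.050 M (fed, over 50 h) | 0.0750 M | 1.00 mM |  | the addition at 5 °C, then warmed to 25 °C; the feed brings no volume worth counting | 5.0 d |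
| ash | 0.050 M | 0.0750 M (fed, over 50 h) | 1.00 mM | 25 °C | all else is in the flask from the start; the feed brings no volume worth counting | 5.0 d |
| cedar | 0.050 M (in portions, 2, over 50 h) | 0.0750 M | 1.00 mM | 25 °C | first portion at the start, last at 50 h | 5.0 d |

- grey (time / d: E / %, G / %): 0.417: 4.2, 2.7; 1.25: 11.2, 4.1; 2.00: 16.1, 6.9; 4.00: 21.1, 8.8; 5.00: 24.1, 9.9; 6.00: 24.1, 10.7
- violet (time / d: E / %, G / %): 0.208: 6.5, 6.9; 0.625: 13.6, 10.7; 1.04: 15.3, 12.6; 1.67: 15.1, 15.8; 2.50: 16.8, 17.8; 3.00: 16.3, 18.9
- red (time / d: E / %, G / %): 0.500: 5.6, 1.3; 0.833: 9.1, 2.0; 1.25: 9.9, 3.5; 2.00: 11.9, 2.8; 4.00: 14.2, 6.6; 6.00: 16.5, 7.2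
- blue (time / d: E / %, G / %): 0.250: 7.7, 6.0; 0.833: 16.9, 14.2; 1.25: 18.3, 16.0; 2.00: 17.9, 17.7; 3.00: 17.5, 22.1

(standard deviation of a reading: 1 percentage point)

1. the flask with the highest share of E in E plus G ("all alike" if they lie within 1.5 percentage points) (elm / larch / birch / ash / cedar / all alike)
2. share of E in E plus G at the end, elm
3. share of E in E plus G at the end, larch
4. share of E in E plus G at the end, birch
5. share of E in E plus G at the end, ash
6. share of E in E plus G at the end, cedar

- the numbers in the tables scatter with a standard deviation of 1 percentage point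

Now the question turned round: for ash to match larch, the mean [Q] in ash while Z reacts would have to come up to the mean [Q] in larch, which starts at 0.0750 M and falls as E forms: blue, with the Z charge of larch, read 18.3% as E at 1.25 d, which leaves about 0.0658 M of Q. But Q enters ash evenly over 50 h, so the mean amount fed in that time is 0.0375 M. The products do not wait for the feed either: violet held by 1.04 d already 79.3% of the E plus G it held at 3.00 d, a time shorter than the feed. So ash should run near S = 0.550, an early share of 35.5%, against 52.4% at the full charge. Elm and cedar have their Q in from the start, as larch has, so this reckoning sets them near larch. Birch gains from the cold, but grey, warmer than 5 °C and with its Z in from the start, held 23.0% as E plus G at 2.00 d. Much of the Z in birch should therefore react after warming, which makes its gain modest.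

The forecast names birch too, with 50% there, 40.5% for elm, 40% for larch and 43% for cedar, but it sets ash at 44%, above larch, where this reckoning sets ash below, and it says “Q's effect is untested, so ash is uncertain”.

Birch comes out highest at 48.8%, elm gives 38.6%, larch 38.5%, cedar 41.6% and ash 22.5%.

    Z + Q ⇌ E (K = 39.0 M⁻¹, k = 8.20 × 10⁻⁵ M⁻¹ s⁻¹, Ea = 59.0 kJ mol⁻¹, ΔH = −24.0 kJ mol⁻¹)
    Z → G (k = 4.60 × 10⁻⁶ s⁻¹, Ea = 94.0 kJ mol⁻¹)
    2 Z → L (k = 2.90 × 10⁻⁴ M⁻¹ s⁻¹, Ea = 71.0 kJ mol⁻¹)
    Z + D → J (k = 0.00110 M⁻¹ s⁻¹, Ea = 63.0 kJ mol⁻¹)
    (constants at 25 °C)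

Ash ends with E at 7.54% and G at 26.0%, where larch has E at 15.7% and G at 25.1%, so its end ratio is 0.464 of the ratio in larch. Carried to birch with 0.045 M of Q, the selectivity per unit of [Q] scales the end ratio of birch by 0.600, to 0.571, a share of 36.3%. That neighbouring flask gives 36.1%.

The runs come from a simulation for an exercise; scatter was added.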